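## The problem

The target **17** is (2S)-5-hydroxy-2-(4-hydroxyphenyl)-6,7-dimethoxy-8-(3-methylbut-2-enyl)chroman-4-one, a flavanone. Ring A is fused to the dihydropyranone ring C along C4a–C8a, and ring B hangs from C2. Every carbon of ring A is substituted (5-OH, 6-OMe, 7-OMe, 8-prenyl), so the prenyl group must be placed at C8 without ambiguity and the C5 oxygen must be told apart from its two methylated neighbours. C2 is the only stereocentre and nothing else in the molecule can direct it, so it has to come from a reagent or catalyst. It is also fragile. Deprotonation at C3 opens ring C by a retro-oxa-Michael reaction to the achiral 2'-hydroxychalcone, the free 4'-phenol makes this easier under base, and the para oxygen of ring B helps the C2–O1 bond to ionise under strong acid. The prenyl olefin rules out hydrogenolysis and hot protic acid, and the two phenols are best released last. The feature that invites a carbenoid route is that C2 is a benzylic carbon bonded to O1. In an open precursor it is the CH2 of an aryl benzyl ether, its C–H bonds are made hydridic by O1 and by the para-oxygenated ring B, and it stands 1,6 to C3, the carbon next to the C4 ketone where a diazo group can be placed.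

## Retrosynthesis

**17 from 16.** The last cut removes the C5 O–CH3 bond and the 4'-O–CH2OCH3 bond. The C5 methoxy group is the only methyl ether that can chelate a Lewis acid together with the C4 carbonyl, so BCl3 should take it alone, and the same reagent cleaves the aryl methoxymethyl ether. Carrying a different group on the C5 oxygen from the start would mean differentiating the two oxygens ortho to the acetyl group of **4**, which costs steps. Precursor **16** has no free phenol and so tolerates all earlier operations. The forward step must be short and cold so that C2–O1 does not ionise and HCl does not add to the prenyl olefin.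

**16 from 14 (through 15).** In the retrosynthetic direction an allyl ester is added at C3. It makes C3 a doubly activated carbon, which is what diazo transfer and a well-behaved carbenoid require. Allyl is preferred to methyl, whose removal with hot halide passes through the C3 enolate and invites ring opening, and to tert-butyl, whose removal needs acid that endangers the prenyl group. The forward reaction has to pass the allyl group to a neutral acceptor on palladium, after which acid **15** loses CO2 through its hydrogen-bonded cyclic form, with no base strong enough to open ring C.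

**14 from 13 (key cut, C2–C3).** Cutting O1–C2 instead would lead to an oxa-Michael closure, and the reversibility of that reaction is the racemisation pathway of flavanones. Cutting C4–C4a would require acylation of a fully substituted ring carbon. The C2–C3 cut removes ring C and both stereocentres of **14** at once and leaves the achiral diazo keto ester **13**, in which ring A is intact. The forward reaction must insert the C3 carbenoid into one of the two enantiotopic benzylic hydrogens and nowhere else.

**13 from 12, and 12 from 10 and 11.** The diazo group comes from diazo transfer to the active methylene of **12**. The C3–CO2allyl bond comes from a crossed Claisen condensation of methyl ketone **10** with diallyl carbonate **11**. The acetyl group of the starting acetophenone thus supplies C3 and C4, and no benzoic acid derivative has to be made. Both steps ask only for tolerance of the benzyl ether, the acetal and the olefin toward base.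

**10 from 9 and 3.** The O1–CH2 bond is cut. This brings in ring B and the future C2 as the primary benzylic alcohol **3**, which is made from **1** through **2** by protection and reduction. A Mitsunobu coupling is preferred to alkylation with the corresponding para-alkoxybenzyl halide, which is labile. The forward step must overcome a phenol that is flanked on both sides and hydrogen-bonded to the ketone.

**9 from 7, 7 from 6, 6 from 4 and 5.** The C8–prenyl bond is cut by a [3,3] shift, which traces **9** to the 1,1-dimethylallyl ether **7**. Direct C-prenylation of the phenol would compete with O-alkylation and chroman formation. The rearrangement is regiospecific, since C3' is the only free ortho position and the para position is blocked by a methoxy group. Ether **7** comes from the propargyl ether **6** by semi-hydrogenation, and **6** from the commercial acetophenone **4** and chloride **5**. Ring A is therefore bought complete and only decorated.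

## Roads not taken

**Alternative 1:** The cut is C3–C4, with C4 reversed in polarity as a 2-aryl-1,3-dithiane. In the forward step n-butyllithium would deprotonate dithiane **A1** and the C4 anion would displace the primary tosylate on C3 (6-exo-tet), giving the dithioketal **A2**.
- Merits: C2 is made before ring closure by established asymmetric reduction chemistry. From **A2** until unmasking, ring C has no carbonyl group, so neither retro-oxa-Michael opening nor a labile C3 ester can touch C2. Through its middle stages this road protects the stereocentre better than the chosen one.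
- Weak points: the stereocentre must survive formation of the O1–C2 ether, an SN2 etherification between a doubly ortho-substituted phenol and a secondary para-alkoxybenzylic alcohol that ionises easily. The hindered dithiane must be lithiated beside an acidic benzylic C2–H. The dithioketal must finally be removed with mercury salts, halonium sources or hypervalent iodine, all of which also attack the prenyl olefin and the electron-rich ring A. The aldehyde needed for **A1** is not at hand from **4**, and the sequence is several steps longer.
- Comparison: the chosen plan creates C2 catalytically from an achiral precursor and takes all carbons of rings A and C from **4**. It pays with a configurationally delicate β-keto ester between steps 9 and 10.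

**Alternative 2:** Three bonds are cut at once (C4a–C4, C4–C3 and O1–C2), leading back to iodophenol **A3**, carbon monoxide and alkyne **A4**. In the forward step PdCl2(PPh3)2, Et2NH and CO would join the three components and close ring C as flavone **A5**. The C2=C3 bond would then have to be reduced enantioselectively.
- Merits: this is the most convergent route. **A5** is achiral and robust, so the C5 demethylation with BCl3 could be done before any stereocentre exists. That is a real advantage over the chosen endgame, which must run this step on the finished stereocentre.
- Weak points: **A3** is a hexasubstituted iodophenol with a prenyl group ortho to the hydroxyl, and electrophilic iodination would sooner cyclise the phenol onto the olefin. Closure to an aurone competes with flavone formation. Enantioselective reduction of a flavone C2=C3 bond is much less developed than the insertion used here, and catalysts able to do it also reduce the C4 ketone and the prenyl olefin. The benzyl ether of **A5** cannot be removed by hydrogenolysis without saturating the side chain.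
- Comparison: the stereocentre would arise in the least precedented step of that route. The chosen plan sets it in a known reaction type and keeps the olefin away from hydrogen throughout.

**Alternative 3:** Ring A is cut at C4a–C5 and traced to the tricarbonyl chain of **A6**, attached to a pre-formed ring C. In the forward step base would form the extended enolate, C4a would attack the methyl ester, methanol would be lost and enolisation would aromatise ring A to give **A7**.
- Merits: the C5 and C7 hydroxyls arrive free and distinct from the C6 methoxy group. The non-chelated C7 hydroxyl can be methylated selectively, so no Lewis-acid demethylation is needed, which is better than the chosen endgame. C2 could be set early by a catalytic asymmetric hetero-Diels–Alder reaction.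
- Weak points: **A6**, with its prenylated and methoxylated chain, needs many steps and can cyclise in other modes (O-acylation, aldol closure). The base needed for the condensation can deprotonate C3 of the dihydropyranone and open O1–C2, so the early stereocentre is exposed at the key step. Ring A of the target can be bought intact as **4**, so building it from a chain adds steps without benefit.
- Comparison: the chosen plan is shorter and uses ring A as purchased. In return it has to accept the late BCl3 step.

Key step: step 9

**Assumptions.**
- The sense of induction of Rh2(PTTL)4 in this insertion cannot be derived safely by analogy. The ligand enantiomer is taken to be whichever turns out to lead to 2S.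
- Acetophenone **4** is treated as a catalogue compound.

## Route

Step 1
Reactants: 1 4-hydroxybenzaldehyde
Product: 2 4-(methoxymethoxy)benzaldehyde
Conditions: MOMCl, iPr2NEt, CH2Cl2, 0 °C to rt
Reagents that add atoms: chloromethyl methyl ether, COCCl
Why: O-alkylation of the phenol with a reactive α-chloro ether (Williamson-type etherification); the aldehyde is inert, and the acetal should survive every later step up to the final Lewis acid.

Step 2
Reactants: 2 4-(methoxymethoxy)benzaldehyde
Product: 3 [4-(methoxymethoxy)phenyl]methanol
Conditions: NaBH4, MeOH, 0 °C
Reagents that add atoms: none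
Why: Borohydride reduction of an aromatic aldehyde to the primary benzylic alcohol; the acetal is stable to hydride.

Step 3
Reactants: 4 1-(2-hydroxy-4,5,6-trimethoxyphenyl)ethanone; 5 3-chloro-3-methylbut-1-yne
Product: 6 1-[2,3,4-trimethoxy-6-(2-methylbut-3-yn-2-yloxy)phenyl]ethanone
Conditions: DBU, CuCl2 (cat.), MeCN, 0 °C to rt
Reagents that add atoms: none
Why: Copper-catalysed O-alkylation of a phenol with a tertiary propargylic chloride is the standard entry to aryl 1,1-dimethylpropargyl ethers; the single phenol of 4 is the only nucleophilic site.

Step 4
Reactants: 6 1-[2,3,4-trimethoxy-6-(2-methylbut-3-yn-2-yloxy)phenyl]ethanone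
Product: 7 1-[2,3,4-trimethoxy-6-(2-methylbut-3-en-2-yloxy)phenyl]ethanone
Conditions: H2 (1 atm), Pd/CaCO3 poisoned with Pb(OAc)2 (Lindlar catalyst), quinoline, EtOAc, rt
Reagents that add atoms: none
Why: Lindlar semi-hydrogenation of the terminal alkyne should stop at the alkene and leave the aryl ketone untouched; without it the propargyl ether would close to a chromene on heating.

Step 5
Reactants: 7 1-[2,3,4-trimethoxy-6-(2-methylbut-3-en-2-yloxy)phenyl]ethanone
Product: 9 1-[2-hydroxy-4,5,6-trimethoxy-3-(3-methylbut-2-enyl)phenyl]ethanone, via Claisen dienone 8 (not isolated)
Conditions: PhNEt2, 130 °C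
Reagents that add atoms: none
Why: Aromatic Claisen rearrangement; the [3,3] shift delivers the allyl terminus to C3', the only free ortho position (the para position carries a methoxy group), and turns the 1,1-dimethylallyl group into the 3-methylbut-2-enyl group; tautomerisation of dienone 8 restores the phenol.

Step 6
Reactants: 9 1-[2-hydroxy-4,5,6-trimethoxy-3-(3-methylbut-2-enyl)phenyl]ethanone; 3 [4-(methoxymethoxy)phenyl]methanol
Product: 10 1-[4,5,6-trimethoxy-2-{[4-(methoxymethoxy)phenyl]methoxy}-3-(3-methylbut-2-enyl)phenyl]ethanone
Conditions: PPh3, DIAD, THF, 0 °C to rt
Reagents that add atoms: none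
Why: Mitsunobu etherification of an acidic, ketone-chelated phenol with a primary benzylic alcohol, a coupling established for ortho-acyl phenols; it avoids the labile para-alkoxybenzyl halide.

Step 7
Reactants: 10 1-[4,5,6-trimethoxy-2-{[4-(methoxymethoxy)phenyl]methoxy}-3-(3-methylbut-2-enyl)phenyl]ethanone; 11 diallyl carbonate
Product: 12 prop-2-enyl 3-[4,5,6-trimethoxy-2-{[4-(methoxymethoxy)phenyl]methoxy}-3-(3-methylbut-2-enyl)phenyl]-3-oxopropanoate
Conditions: NaH, THF, reflux; then AcOH
Reagents that add atoms: none
Why: Crossed Claisen condensation of the methyl ketone enolate with a carbonate; the acetyl group is the only enolisable position, and formation of the sodium enolate of the β-keto ester drives the reaction.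

Step 8
Reactants: 12 prop-2-enyl 3-[4,5,6-trimethoxy-2-{[4-(methoxymethoxy)phenyl]methoxy}-3-(3-methylbut-2-enyl)phenyl]-3-oxopropanoate
Product: 13 prop-2-enyl 2-diazo-3-[4,5,6-trimethoxy-2-{[4-(methoxymethoxy)phenyl]methoxy}-3-(3-methylbut-2-enyl)phenyl]-3-oxopropanoate
Conditions: 4-acetamidobenzenesulfonyl azide, Et3N, MeCN, 0 °C to rt
Reagents that add atoms: 4-acetamidobenzenesulfonyl azide, CC(=O)Nc1ccc(cc1)S(=O)(=O)N=[N+]=[N-]
Why: Regitz diazo transfer to the active methylene of a β-keto ester, a general and mild reaction that none of the other groups should disturb.

Step 9
Reactants: 13 prop-2-enyl 2-diazo-3-[4,5,6-trimethoxy-2-{[4-(methoxymethoxy)phenyl]methoxy}-3-(3-methylbut-2-enyl)phenyl]-3-oxopropanoate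
Product: 14 prop-2-enyl (2S,3R)-5,6,7-trimethoxy-2-[4-(methoxymethoxy)phenyl]-8-(3-methylbut-2-enyl)-4-oxochromane-3-carboxylate (2,3-trans)
Conditions: Rh2(PTTL)4 (dirhodium tetrakis[N-phthaloyl-tert-leucinate], 1 mol%, antipode chosen for 2S), CH2Cl2, 0 °C to rt, slow addition of 13
Reagents that add atoms: none
Why: The dirhodium complex takes up the diazo carbon of 13, nitrogen leaves and an electrophilic acceptor/acceptor rhodium carbenoid stands at C3. It should insert into one C–H bond of the OCH2Ar group through a three-centre, hydride-transfer-like transition state in which C2–C3 forms as hydrogen moves to C3 and the catalyst is released. The closest known reaction type is the enantioselective dirhodium-carboxylate-catalysed intramolecular C–H insertion of ortho-alkoxyaryl diazo ketones and diazo keto esters next to the ether oxygen, which gives 2-substituted chroman-4-ones. Ring C closes as a six-membered ring by 1,6-insertion (C3, C4, C4a, C8a, O1 and C2 in a chair-like array), and no smaller ring can form because O1 carries no hydrogen and no C–H bond lies closer to C3. C2 is set by the catalyst alone: the wall of phthalimido groups lets only one of the two enantiotopic benzylic hydrogens reach the carbenoid, the antipode of the ligand being chosen for 2S. C3 is not under kinetic control, since the β-keto ester enolises and should settle as the trans isomer with aryl and ester groups both equatorial, and this centre is erased in step 10. The step needs insertion at OCH2Ar to beat oxonium ylide formation at O1 followed by benzyl shift, insertion into the C5 methoxy group, and cyclopropanation of the prenyl or allyl olefin. The substrate helps: the target C–H bond is activated twice (by O1 and by the para-alkoxyphenyl ring), the two ortho substituents turn the O–CH2 bond out of the plane of ring A and hold it over C3, the methoxy C–H bonds are primary, the prenyl olefin could be reached only through a seven-membered ring, and the allyl ester would have to adopt its disfavoured s-cis form.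

Step 10
Reactants: 14 prop-2-enyl (2S,3R)-5,6,7-trimethoxy-2-[4-(methoxymethoxy)phenyl]-8-(3-methylbut-2-enyl)-4-oxochromane-3-carboxylate
Product: 16 (2S)-5,6,7-trimethoxy-2-[4-(methoxymethoxy)phenyl]-8-(3-methylbut-2-enyl)chroman-4-one, via beta-keto acid 15 (not isolated)
Conditions: Pd(OAc)2 (5 mol%), PPh3, HCO2H (slight excess over amine), Et3N, THF, rt then 40 °C
Reagents that add atoms: none
Why: Tsuji-type deallylation of an allyl β-keto ester: zerovalent palladium formed in situ ionises the allyl ester, formate reduces the allyl fragment to propene, and acid 15 loses CO2 through its cyclic hydrogen-bonded form; the buffered, slightly acidic medium leaves no free base to open ring C, so C2 should be retained.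

Step 11
Reactants: 16 (2S)-5,6,7-trimethoxy-2-[4-(methoxymethoxy)phenyl]-8-(3-methylbut-2-enyl)chroman-4-one
Product: 17 (2S)-5-hydroxy-2-(4-hydroxyphenyl)-6,7-dimethoxy-8-(3-methylbut-2-enyl)chroman-4-one
Conditions: BCl3, CH2Cl2, −78 to 0 °C; aqueous work-up kept at or below pH 7
Reagents that add atoms: none
Why: Chelation-controlled ether cleavage: BCl3 bound to the C4 carbonyl removes only the peri methoxy group at C5 and also cleaves the aryl methoxymethyl ether; the prenyl group has no ortho hydroxyl to cyclise onto, and the short, cold, base-free treatment is chosen to keep C2 intact.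

## Compound list

1 | 4-hydroxybenzaldehyde | O=Cc1ccc(O)cc1 | starting material
2 | 4-(methoxymethoxy)benzaldehyde | COCOc1ccc(C=O)cc1 | intermediate
3 | [4-(methoxymethoxy)phenyl]methanol | COCOc1ccc(CO)cc1 | intermediate
4 | 1-(2-hydroxy-4,5,6-trimethoxyphenyl)ethanone (2'-hydroxy-4',5',6'-trimethoxyacetophenone) | CC(=O)c1c(O)cc(OC)c(OC)c1OC | starting material
5 | 3-chloro-3-methylbut-1-yne | CC(C)(Cl)C#C | starting material
6 | 1-[2,3,4-trimethoxy-6-(2-methylbut-3-yn-2-yloxy)phenyl]ethanone | CC(=O)c1c(OC(C)(C)C#C)cc(OC)c(OC)c1OC | intermediate
7 | 1-[2,3,4-trimethoxy-6-(2-methylbut-3-en-2-yloxy)phenyl]ethanone | CC(=O)c1c(OC(C)(C)C=C)cc(OC)c(OC)c1OC | intermediate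
8 | 2-acetyl-3,4,5-trimethoxy-6-(3-methylbut-2-enyl)cyclohexa-2,4-dien-1-one | CC(=O)C1=C(OC)C(OC)=C(OC)C(CC=C(C)C)C1=O | intermediate (not isolated)
9 | 1-[2-hydroxy-4,5,6-trimethoxy-3-(3-methylbut-2-enyl)phenyl]ethanone | CC(=O)c1c(O)c(CC=C(C)C)c(OC)c(OC)c1OC | intermediate
10 | 1-[4,5,6-trimethoxy-2-{[4-(methoxymethoxy)phenyl]methoxy}-3-(3-methylbut-2-enyl)phenyl]ethanone | CC(=O)c1c(OCc2ccc(OCOC)cc2)c(CC=C(C)C)c(OC)c(OC)c1OC | intermediate
11 | diallyl carbonate (bis(prop-2-enyl) carbonate) | C=CCOC(=O)OCC=C | starting material
12 | prop-2-enyl 3-[4,5,6-trimethoxy-2-{[4-(methoxymethoxy)phenyl]methoxy}-3-(3-methylbut-2-enyl)phenyl]-3-oxopropanoate | C=CCOC(=O)CC(=O)c1c(OCc2ccc(OCOC)cc2)c(CC=C(C)C)c(OC)c(OC)c1OC | intermediate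
13 | prop-2-enyl 2-diazo-3-[4,5,6-trimethoxy-2-{[4-(methoxymethoxy)phenyl]methoxy}-3-(3-methylbut-2-enyl)phenyl]-3-oxopropanoate | C=CCOC(=O)C(=[N+]=[N-])C(=O)c1c(OCc2ccc(OCOC)cc2)c(CC=C(C)C)c(OC)c(OC)c1OC | intermediate
14 | prop-2-enyl (2S,3R)-5,6,7-trimethoxy-2-[4-(methoxymethoxy)phenyl]-8-(3-methylbut-2-enyl)-4-oxochromane-3-carboxylate (2,3-trans) | COc1c(OC)c2c(c(CC=C(C)C)c1OC)O[C@H](c1ccc(OCOC)cc1)[C@@H](C(=O)OCC=C)C2=O | intermediate
15 | (2S,3R)-5,6,7-trimethoxy-2-[4-(methoxymethoxy)phenyl]-8-(3-methylbut-2-enyl)-4-oxochromane-3-carboxylic acid | COc1c(OC)c2c(c(CC=C(C)C)c1OC)O[C@H](c1ccc(OCOC)cc1)[C@@H](C(=O)O)C2=O | intermediate (not isolated)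
16 | (2S)-5,6,7-trimethoxy-2-[4-(methoxymethoxy)phenyl]-8-(3-methylbut-2-enyl)chroman-4-one | COc1c(OC)c2c(c(CC=C(C)C)c1OC)O[C@H](c1ccc(OCOC)cc1)CC2=O | intermediate
17 | (2S)-5-hydroxy-2-(4-hydroxyphenyl)-6,7-dimethoxy-8-(3-methylbut-2-enyl)chroman-4-one | COc1c(O)c2c(c(CC=C(C)C)c1OC)O[C@H](c1ccc(O)cc1)CC2=O | target

## Step count and least certain steps

Total: 11 steps. Longest linear sequence: 9 steps (from 4 to 17, steps 3 to 11). The branch from 1 supplies alcohol 3 in 2 steps.

**Step 9 (key step).** The carbenoid may be diverted by attack of the O1 lone pair, followed by a 1,2-benzyl shift of the resulting oxonium ylide, or by cyclopropanation on the ester side. Discrimination between the two enantiotopic hydrogens may also be incomplete with so electron-rich a benzyl group, whose insertion has much hydride-transfer character. Fallback: starting from 9, heating with N,N-dimethylformamide dimethyl acetal should give the enaminone (E)-3-(dimethylamino)-1-[2-hydroxy-4,5,6-trimethoxy-3-(3-methylbut-2-enyl)phenyl]prop-2-en-1-one F1. Brief treatment with dilute HCl in CH2Cl2 should close it, with loss of dimethylamine, to 5,6,7-trimethoxy-8-(3-methylbut-2-enyl)chromen-4-one F2. A rhodium-catalysed asymmetric 1,4-addition of purchased 4-(methoxymethoxy)phenylboronic acid ([Rh(OH)(cod)]2 with a chiral bisphosphine, antipode chosen for 2S, aqueous dioxane) would then give 16, where the route is rejoined before step 11.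

**Step 11.** Under the Lewis acid the C2–O1 bond may ionise, helped by the para oxygen of ring B, or ring C may open and reclose, in either case with erosion of enantiopurity. HCl may also add to the prenyl olefin, and demethylation may go on to the C6 ether. Fallback: starting from 16, MgI2·OEt2 in toluene/THF at about 60 °C should remove only the chelated C5 methyl group and give (2S)-5-hydroxy-6,7-dimethoxy-2-[4-(methoxymethoxy)phenyl]-8-(3-methylbut-2-enyl)chroman-4-one F3. The acetal is then cleaved separately with dilute HCl in methanol at room temperature, which arrives at 17.

**Step 10.** The allylpalladium intermediate may alkylate C3 after decarboxylation instead of being reduced, or the palladium enolate may lose hydride to give the flavone. Any free amine may open the β-keto ester by retro-oxa-Michael reaction before CO2 is lost, with loss of configuration at C2. Fallback: starting from 10, the ester is dispensed with altogether. LiHMDS and 2,2,2-trifluoroethyl trifluoroacetate should give the activated diketone 4,4,4-trifluoro-1-[4,5,6-trimethoxy-2-{[4-(methoxymethoxy)phenyl]methoxy}-3-(3-methylbut-2-enyl)phenyl]butane-1,3-dione F4. Methanesulfonyl azide, Et3N and water in MeCN should convert it by detrifluoroacetylative diazo transfer into the terminal diazo ketone 2-diazo-1-[4,5,6-trimethoxy-2-{[4-(methoxymethoxy)phenyl]methoxy}-3-(3-methylbut-2-enyl)phenyl]ethanone F5. Insertion with a chiral dirhodium carboxylate such as Rh2(BSP)4 (dirhodium tetrakis[N-benzenesulfonylprolinate], enantiomer matched to the required C2 configuration) would then give 16 directly.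

**Step 6.** The phenol is flanked by the prenyl and acetyl groups and is hydrogen-bonded to the ketone, so the coupling may be slow and the activated benzylic alcohol may be consumed by transfer to the hydrazide or by self-condensation. Fallback: starting from 3, an Appel reaction (CBr4, PPh3, CH2Cl2, 0 °C) should give 1-(bromomethyl)-4-(methoxymethoxy)benzene F6, to be used at once. Williamson alkylation of 9 with it (K2CO3, DMF, rt) would arrive at 10.

**Step 3.** The tertiary propargylic chloride may eliminate to the enyne faster than it alkylates the chelated, weakly nucleophilic phenol, and the product ether may lose its tertiary group on handling. Fallback: starting from 4, the 1,1-dimethylallyl group is introduced in one operation by a Tsuji–Trost O-allylation. The carbonate 2-methylbut-3-en-2-yl 2-methylpropyl carbonate F7, made from 2-methylbut-3-en-2-ol and isobutyl chloroformate, is treated with 4 and Pd(PPh3)4 in THF at 0 °C. The branched ether 7 is expected, which rejoins the route before step 5 and bypasses 6.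

## Further compounds

F1 | step 9 | (E)-3-(dimethylamino)-1-[2-hydroxy-4,5,6-trimethoxy-3-(3-methylbut-2-enyl)phenyl]prop-2-en-1-one | CN(C)/C=C/C(=O)c1c(O)c(CC=C(C)C)c(OC)c(OC)c1OC
F2 | step 9 | 5,6,7-trimethoxy-8-(3-methylbut-2-enyl)chromen-4-one | COc1c(OC)c2c(c(CC=C(C)C)c1OC)OC=CC2=O
F3 | step 11 | (2S)-5-hydroxy-6,7-dimethoxy-2-[4-(methoxymethoxy)phenyl]-8-(3-methylbut-2-enyl)chroman-4-one | COc1c(O)c2c(c(CC=C(C)C)c1OC)O[C@H](c1ccc(OCOC)cc1)CC2=O
F4 | step 10 | 4,4,4-trifluoro-1-[4,5,6-trimethoxy-2-{[4-(methoxymethoxy)phenyl]methoxy}-3-(3-methylbut-2-enyl)phenyl]butane-1,3-dione | O=C(CC(=O)C(F)(F)F)c1c(OCc2ccc(OCOC)cc2)c(CC=C(C)C)c(OC)c(OC)c1OC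
F5 | step 10 | 2-diazo-1-[4,5,6-trimethoxy-2-{[4-(methoxymethoxy)phenyl]methoxy}-3-(3-methylbut-2-enyl)phenyl]ethanone | [N-]=[N+]=CC(=O)c1c(OCc2ccc(OCOC)cc2)c(CC=C(C)C)c(OC)c(OC)c1OC
F6 | step 6 | 1-(bromomethyl)-4-(methoxymethoxy)benzene | COCOc1ccc(CBr)cc1
F7 | step 3 | 2-methylbut-3-en-2-yl 2-methylpropyl carbonate | CC(C)COC(=O)OC(C)(C)C=C
A1 | alternative 1 | 2-[4,5,6-trimethoxy-2-[(1S)-1-[4-(methoxymethoxy)phenyl]-3-[(4-methylphenyl)sulfonyloxy]propoxy]-3-(3-methylbut-2-enyl)phenyl]-1,3-dithiane | COc1c(OC)c(C2SCCCS2)c(O[C@H](c2ccc(OCOC)cc2)CCOS(=O)(=O)c2ccc(C)cc2)c(CC=C(C)C)c1OC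
A2 | alternative 1 | (2S)-5,6,7-trimethoxy-2-[4-(methoxymethoxy)phenyl]-8-(3-methylbut-2-enyl)chroman-4-one propane-1,3-diyl dithioketal | COc1c(OC)c2c(c(CC=C(C)C)c1OC)O[C@H](c1ccc(OCOC)cc1)CC21SCCCS1
A3 | alternative 2 | 2-iodo-3,4,5-trimethoxy-6-(3-methylbut-2-enyl)phenol | COc1c(OC)c(I)c(O)c(CC=C(C)C)c1OC
A4 | alternative 2 | 1-(benzyloxy)-4-ethynylbenzene | C#Cc1ccc(OCc2ccccc2)cc1
A5 | alternative 2 | 2-[4-(benzyloxy)phenyl]-5,6,7-trimethoxy-8-(3-methylbut-2-enyl)chromen-4-one | COc1c(OC)c2c(c(CC=C(C)C)c1OC)OC(c1ccc(OCc3ccccc3)cc1)=CC2=O
A6 | alternative 3 | methyl 2-methoxy-4-[(2S)-2-[4-(methoxymethoxy)phenyl]-4-oxo-2,3-dihydropyran-6-yl]-7-methyl-3-oxooct-6-enoate | COC(=O)C(OC)C(=O)C(CC=C(C)C)C1=CC(=O)C[C@@H](c2ccc(OCOC)cc2)O1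
A7 | alternative 3 | (2S)-5,7-dihydroxy-6-methoxy-2-[4-(methoxymethoxy)phenyl]-8-(3-methylbut-2-enyl)chroman-4-one | COc1c(O)c2c(c(CC=C(C)C)c1O)O[C@H](c1ccc(OCOC)cc1)CC2=O
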